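**Plan**

- Feature: in the lactone ring (C1, O2, C3, C3a, C7a) the acyl carbon C1 sits on C7a and the oxygen-bearing C3–H sits on the adjacent C3a. The phthalide is therefore an isomer of the open 2-acylbenzaldehyde (CHO on C7a, C3 ketone on C3a), differing only in the place of one hydrogen and one C–O bond.
- Cuts: first C1–O2 and C3–H (hydroacylation), then C3–C3a (aryl Grignard reagent plus chain aldehyde), then C8'–C9' (alkyl Grignard reagent plus terminal epoxide). The C13' ketone goes back to a terminal alkene and the formyl carbon C1 to a Vilsmeier–Haack formylation.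
- Forward: the C15 chain is joined first (C9 + C6), its primary end is oxidised and the C10' hydroxyl acetylated. The arene is then attached, both carbonyl groups are unveiled, and the lactone, the only ring to be made, closes last.
- Stereochemistry: C10' (R) comes from purchased (S)-2-(but-3-en-1-yl)oxirane and is never touched. C3 (S) is set by the chiral bisphosphine on rhodium in the last step.

Key step: step 9

Remark: the (1S,1'S,2R,2'R) antipode of Duanphos is assigned to Re-face hydride delivery, that is to the (S)-phthalide, by analogy with simple 3-alkylphthalides; both antipodes are sold, so a reversed sense would be answered by the mirror-image ligand.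

**Step 1**
Reactants: 1 1-bromo-3,5-dimethoxybenzene
Product: 3 2-bromo-4,6-dimethoxybenzaldehyde, via iminium chloride 2 (not isolated)
Conditions: POCl3, DMF, 0 → 90 °C; then H2O, 0 °C → rt
Reagents that add atoms: N,N-dimethylformamide CN(C)C=O; water O
Why: Vilsmeier–Haack formylation: the chloroiminium ion made from DMF and POCl3 should attack the ring carbon para to one methoxy group and ortho to the other (next to bromine) in preference to the more crowded carbon between the two methoxy groups, and water then hydrolyses iminium chloride 2 to the aldehyde.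

**Step 2**
Reactants: 3 2-bromo-4,6-dimethoxybenzaldehyde
Product: 4 2-(2-bromo-4,6-dimethoxyphenyl)-1,3-dioxolane
Conditions: HOCH2CH2OH, p-TsOH·H2O (cat.), toluene, reflux, Dean–Stark trap
Reagents that add atoms: ethane-1,2-diol OCCO
Why: Acid-catalysed acetalisation driven by azeotropic removal of water masks the formyl group, the later C1, so that the aryl bromide can be turned into a Grignard reagent in step 6.

**Step 3**
Reactants: 5 9-bromononan-1-ol; 6 (S)-2-(but-3-en-1-yl)oxirane
Product: 9 (R)-pentadec-14-ene-1,11-diol, via bromo alkoxide 7 (not isolated), via alkoxide Grignard reagent 8 (not isolated)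
Conditions: MeMgCl (1.0 equiv), THF, −20 °C; Mg turnings, THF, reflux; CuI (10 mol %), then 6, −30 → 0 °C
Reagents that add atoms: none
Why: Copper-catalysed SN2 opening of a terminal epoxide by a primary alkyl Grignard reagent, whose own hydroxyl is first masked as the magnesium alkoxide by one equivalent of MeMgCl; attack takes place at the unsubstituted epoxide carbon, so no bond to the stereocentre is broken and the descriptor changes from (S) to (R) only because the CIP ranking of the two carbon branches is reversed.

**Step 4**
Reactants: 9 (R)-pentadec-14-ene-1,11-diol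
Product: 10 (R)-11-hydroxypentadec-14-enal
Conditions: TEMPO (10 mol %), PhI(OAc)2 (1.1 equiv), CH2Cl2, 0 °C → rt
Reagents that add atoms: none
Why: Oxoammonium oxidation (TEMPO with PhI(OAc)2 as terminal oxidant), which for steric reasons takes the primary alcohol far faster than the secondary one, stops at the aldehyde in the absence of water and leaves the alkene alone, while the 1,11-spacing rules out lactol formation.

**Step 5**
Reactants: 10 (R)-11-hydroxypentadec-14-enal
Product: 11 (R)-11-acetoxypentadec-14-enal
Conditions: Ac2O, pyridine, DMAP (cat.), CH2Cl2, 0 °C → rt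
Reagents that add atoms: acetic anhydride CC(=O)OC(C)=O
Why: DMAP-catalysed acetylation of the secondary alcohol, which takes place at oxygen and therefore with retention at C11, under conditions too mild to enol-acetylate the aldehyde.

**Step 6**
Reactants: 4 2-(2-bromo-4,6-dimethoxyphenyl)-1,3-dioxolane; 11 (R)-11-acetoxypentadec-14-enal
Product: 13 (5R)-15-[2-(1,3-dioxolan-2-yl)-3,5-dimethoxyphenyl]-15-hydroxypentadec-1-en-5-yl acetate (both C15 epimers), via arylmagnesium bromide 12 (not isolated)
Conditions: 4, Mg turnings, I2 (trace), THF, 45 °C; then 12 run into 11, THF, −40 → 0 °C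
Reagents that add atoms: none
Why: Grignard addition to an aldehyde: at low temperature and with the reagent run into the aldehyde, the arylmagnesium species should add to the formyl group much faster than to the hindered secondary acetate, and the new carbinol centre, formed without control, is erased in step 7.

**Step 7**
Reactants: 13 (5R)-15-[2-(1,3-dioxolan-2-yl)-3,5-dimethoxyphenyl]-15-hydroxypentadec-1-en-5-yl acetate
Product: 14 (R)-15-[2-(1,3-dioxolan-2-yl)-3,5-dimethoxyphenyl]-15-oxopentadec-1-en-5-yl acetate
Conditions: Dess–Martin periodinane, NaHCO3, CH2Cl2, 0 °C → rt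
Reagents that add atoms: none
Why: Dess–Martin oxidation of the secondary benzylic alcohol to the aryl ketone, buffered with NaHCO3 so that the liberated acetic acid cannot ionise the electron-rich aryl acetal or let the hydroxyl close onto it.

**Step 8**
Reactants: 14 (R)-15-[2-(1,3-dioxolan-2-yl)-3,5-dimethoxyphenyl]-15-oxopentadec-1-en-5-yl acetate
Product: 16 (R)-1-(2-formyl-3,5-dimethoxyphenyl)-1,14-dioxopentadecan-11-yl acetate, via methyl ketone acetal 15 (not isolated)
Conditions: PdCl2 (10 mol %), CuCl (cat.), O2 (1 atm), DMF/H2O 7:1, rt; then 1 M HCl, rt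
Reagents that add atoms: water O
Why: Tsuji–Wacker oxidation of the monosubstituted alkene, in which water adds at the internal carbon (Markovnikov) to give the methyl ketone, followed in the same flask by acid hydrolysis of the dioxolane, so that any acetal loss during the oxidation is of no consequence while the acetate survives the dilute acid.

**Step 9**
Reactants: 16 (R)-1-(2-formyl-3,5-dimethoxyphenyl)-1,14-dioxopentadecan-11-yl acetate
Product: 17 (S)-3-[(R)-10-acetoxy-13-oxotetradecyl]-5,7-dimethoxyisobenzofuran-1(3H)-one
Conditions: [Rh(cod)Cl]2 (5 mol %), (1S,1'S,2R,2'R)-Duanphos (10 mol %), AgNO3 (10 mol %), toluene, 75–100 °C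
Reagents that add atoms: none
Why: Chloride abstraction by AgNO3 leaves a bisphosphine complex of monovalent rhodium that adds oxidatively to the aldehyde C–H bond of 16, and in the resulting acyl hydride of trivalent rhodium the oxygen of the neighbouring C3 ketone takes up a coordination site. Insertion of that C=O into Rh–H makes the C3–H bond and a six-membered rhodacycle (Rh, C1, C7a, C3a, C3, O2), and C1–O2 reductive elimination then releases the product, so the one ring formed, the five-membered lactone, closes in a formally 5-exo-trig way at the acyl carbon. The closest known reaction type is the rhodium–Duanphos-catalysed enantioselective ketone hydroacylation of 2-acylbenzaldehydes bearing n-alkyl ketones to 3-alkylphthalides, the substrate class to which 16 belongs. The C3 configuration is decided in the hydride transfer, where the tert-butyl groups on the stereogenic phosphorus atoms should leave only the Re face of the ketone open, whereas the C10' centre lies ten atoms away, exerts no influence and is not touched. The step needs chemoselectivity for the aryl ketone over the C13' methyl ketone and the acetate, which is secured because only the ortho ketone can chelate the acyl hydride. It also needs insertion to outrun loss of CO, which the chelate and the coordinating nitrate counter-ion should favour.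

**Compound list**

1 | 1-bromo-3,5-dimethoxybenzene | COc1cc(Br)cc(OC)c1 | starting material
2 | (2-bromo-4,6-dimethoxybenzylidene)dimethylammonium chloride | COc1cc(Br)c(C=[N+](C)C)c(OC)c1.[Cl-] | intermediate
3 | 2-bromo-4,6-dimethoxybenzaldehyde | COc1cc(Br)c(C=O)c(OC)c1 | intermediate
4 | 2-(2-bromo-4,6-dimethoxyphenyl)-1,3-dioxolane | COc1cc(Br)c(C2OCCO2)c(OC)c1 | intermediate
5 | 9-bromononan-1-ol | OCCCCCCCCCBr | starting material
6 | (S)-2-(but-3-en-1-yl)oxirane | C=CCC[C@H]1CO1 | starting material
7 | chloromagnesium 9-bromononan-1-olate | Cl[Mg]OCCCCCCCCCBr | intermediate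
8 | chloromagnesium 9-(bromomagnesio)nonan-1-olate | Cl[Mg]OCCCCCCCCC[Mg]Br | intermediate
9 | (R)-pentadec-14-ene-1,11-diol | OCCCCCCCCCC[C@H](CCC=C)O | intermediate
10 | (R)-11-hydroxypentadec-14-enal | O=CCCCCCCCCC[C@H](CCC=C)O | intermediate
11 | (R)-11-acetoxypentadec-14-enal | O=CCCCCCCCCC[C@H](CCC=C)OC(C)=O | intermediate
12 | [2-(1,3-dioxolan-2-yl)-3,5-dimethoxyphenyl]magnesium bromide | COc1cc([Mg]Br)c(C2OCCO2)c(OC)c1 | intermediate
13 | (5R)-15-[2-(1,3-dioxolan-2-yl)-3,5-dimethoxyphenyl]-15-hydroxypentadec-1-en-5-yl acetate, both C15 epimers | COc1cc(OC)c(C2OCCO2)c(c1)C(O)CCCCCCCCC[C@H](CCC=C)OC(C)=O | intermediate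
14 | (R)-15-[2-(1,3-dioxolan-2-yl)-3,5-dimethoxyphenyl]-15-oxopentadec-1-en-5-yl acetate | COc1cc(OC)c(C2OCCO2)c(c1)C(=O)CCCCCCCCC[C@H](CCC=C)OC(C)=O | intermediate
15 | (R)-1-[2-(1,3-dioxolan-2-yl)-3,5-dimethoxyphenyl]-1,14-dioxopentadecan-11-yl acetate | COc1cc(OC)c(C2OCCO2)c(c1)C(=O)CCCCCCCCC[C@H](CCC(C)=O)OC(C)=O | intermediate
16 | (R)-1-(2-formyl-3,5-dimethoxyphenyl)-1,14-dioxopentadecan-11-yl acetate | COc1cc(OC)c(C=O)c(c1)C(=O)CCCCCCCCC[C@H](CCC(C)=O)OC(C)=O | intermediate
17 | (S)-3-[(R)-10-acetoxy-13-oxotetradecyl]-5,7-dimethoxyisobenzofuran-1(3H)-one | COc1cc(OC)c2c(c1)[C@H](CCCCCCCCC[C@H](CCC(C)=O)OC(C)=O)OC2=O | target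

Total step count: 9
Longest linear sequence: 7 steps (from 5 through steps 3 to 9)

**Steps most likely to fail**

**Step 9.**
- What may go wrong: oxidative addition to a formyl group flanked by two ortho substituents on an electron-rich ring may be slow. The acyl hydride may lose CO, the keto aldehyde may undergo intramolecular aldol closure on long heating, or facial discrimination may be incomplete.
- Route of the fallback: it sets out from 16 and comes back at 17, replacing the isomerisation by an oxidation followed by an enantioselective reduction.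
- First, Pinnick oxidation (NaClO2, NaH2PO4, 2-methylbut-2-ene, t-BuOH/H2O) should convert the formyl group into 2-[(R)-11-acetoxy-14-oxopentadecanoyl]-4,6-dimethoxybenzoic acid F1.
- MeI and K2CO3 in DMF should then give methyl 2-[(R)-11-acetoxy-14-oxopentadecanoyl]-4,6-dimethoxybenzoate F2.
- Asymmetric transfer hydrogenation with RuCl[(S,S)-TsDPEN](p-cymene) in HCO2H/Et3N reduces aryl alkyl ketones to (S)-carbinols and takes dialkyl ketones far more slowly. It should give methyl 2-[(1S,11R)-11-acetoxy-1-hydroxy-14-oxopentadecyl]-4,6-dimethoxybenzoate F3, whose hydroxyl closes onto the neighbouring ester to give 17.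

**Step 6.**
- What may go wrong: competing attack of the organomagnesium reagent on the acetate, enolisation of the aldehyde, or closure of the new benzylic hydroxyl onto the labile acetal during work-up and purification.
- Route of the fallback: it sets out from 11 and from the Grignard reagent 12 and comes back at 14. It forms the aryl ketone directly by acylation and so avoids the benzylic alcohol altogether.
- Pinnick oxidation of 11 should give (R)-11-acetoxypentadec-14-enoic acid F4, and oxalyl chloride with catalytic DMF should give (R)-11-acetoxypentadec-14-enoyl chloride F5.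
- Transmetalation of 12 with ZnCl2 should give [2-(1,3-dioxolan-2-yl)-3,5-dimethoxyphenyl]zinc chloride F6.
- Negishi-type acylation of F6 with F5 under Pd(PPh3)4 in THF tolerates esters and should deliver 14.

**Step 3.**
- What may go wrong: magnesium insertion into the poorly soluble bromo alkoxide may be incomplete, Wurtz coupling may consume the bromide, and the opening of the volatile epoxide may then stall.
- Route of the fallback: it sets out from 5 and comes back at 11. It uses a silyl ether in place of the alkoxide mask and reverses the order of acetylation and oxidation.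
- TBSCl and imidazole should give (9-bromononyloxy)(tert-butyl)dimethylsilane F7, and magnesium in THF should give {9-[(tert-butyldimethylsilyl)oxy]nonyl}magnesium bromide F8.
- CuI-catalysed opening of 6 should give (R)-15-[(tert-butyldimethylsilyl)oxy]pentadec-1-en-5-ol F9.
- Acetylation should give (R)-15-[(tert-butyldimethylsilyl)oxy]pentadec-1-en-5-yl acetate F10, and HF·pyridine should give (R)-15-hydroxypentadec-1-en-5-yl acetate F11.
- Dess–Martin oxidation of F11 should give 11.

**Further compounds**

F1 | step 9 | 2-[(R)-11-acetoxy-14-oxopentadecanoyl]-4,6-dimethoxybenzoic acid | COc1cc(OC)c(C(O)=O)c(c1)C(=O)CCCCCCCCC[C@H](CCC(C)=O)OC(C)=O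
F2 | step 9 | methyl 2-[(R)-11-acetoxy-14-oxopentadecanoyl]-4,6-dimethoxybenzoate | COc1cc(OC)c(C(=O)OC)c(c1)C(=O)CCCCCCCCC[C@H](CCC(C)=O)OC(C)=O
F3 | step 9 | methyl 2-[(1S,11R)-11-acetoxy-1-hydroxy-14-oxopentadecyl]-4,6-dimethoxybenzoate | COc1cc(OC)c(C(=O)OC)c(c1)[C@@H](O)CCCCCCCCC[C@H](CCC(C)=O)OC(C)=O
F4 | step 6 | (R)-11-acetoxypentadec-14-enoic acid | OC(=O)CCCCCCCCC[C@H](CCC=C)OC(C)=O
F5 | step 6 | (R)-11-acetoxypentadec-14-enoyl chloride | ClC(=O)CCCCCCCCC[C@H](CCC=C)OC(C)=O
F6 | step 6 | [2-(1,3-dioxolan-2-yl)-3,5-dimethoxyphenyl]zinc chloride | COc1cc([Zn]Cl)c(C2OCCO2)c(OC)c1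
F7 | step 3 | (9-bromononyloxy)(tert-butyl)dimethylsilane | CC(C)(C)[Si](C)(C)OCCCCCCCCCBr
F8 | step 3 | {9-[(tert-butyldimethylsilyl)oxy]nonyl}magnesium bromide | CC(C)(C)[Si](C)(C)OCCCCCCCCC[Mg]Br
F9 | step 3 | (R)-15-[(tert-butyldimethylsilyl)oxy]pentadec-1-en-5-ol | CC(C)(C)[Si](C)(C)OCCCCCCCCCC[C@H](CCC=C)O
F10 | step 3 | (R)-15-[(tert-butyldimethylsilyl)oxy]pentadec-1-en-5-yl acetate | CC(C)(C)[Si](C)(C)OCCCCCCCCCC[C@H](CCC=C)OC(C)=O
F11 | step 3 | (R)-15-hydroxypentadec-1-en-5-yl acetate | OCCCCCCCCCC[C@H](CCC=C)OC(C)=O
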